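**Retrosynthetic overview**

1. The aryl ether is made last (Mitsunobu reaction of umbelliferone with a tetraol). The side-chain carbinol comes unchanged from (R)-linalool.
2. Ring numbering used below: C1 = CHOH, C2 = CMe2, C3 = CH carrying the side chain, C4 = C(OH)CH3, C5 and C6 = CH2. The enabling feature is that the two oxygen-bearing ring carbons C1 and C4 are para, and each is the middle atom of a three-carbon unit (C6–C1–C2 and C3–C4–C5).
3. The cyclohexane therefore splits into 3-methylbutan-2-one (nucleophilic at both α-carbons, gem-dimethyl already present) and a 2-nitroallyl acetate (electrophilic at both ends, nitro = masked C4 carbonyl). Bonds C2–C3 and C5–C6 are formed together in a [3+3] carbocyclisation of the ketone's (S)-1-phenylethylamine imine, which sets C3.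
4. After the ring: C1 ketone to the equatorial alcohol (conformational lock), nitro to C4 ketone, methyl addition (sets C4), reoxidation and bulky-hydride reduction (sets C1, axial).
5. The cyclohexane is the only ring formed (step 8); the coumarin is bought, and a 1,3-dioxane serves as a temporary protecting ring (steps 2 to 13).

Key step: step 8

Assumption: (R)-(−)-linalool of high enantiomeric purity is taken as commercial, and the facial sense in step 8 follows the accepted transition-state model for 1-phenylethylamine-derived secondary enamines (attack anti to phenyl, acceptor nitro group over the N–H).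

**Route**

Step 1
Reactants: 1 (R)-(−)-linalool
Product: 3 (3R)-3,7-dimethyloct-6-ene-1,3-diol, via alkylborane 2 (not isolated)
Conditions: 9-BBN, THF, 0 °C to rt; then NaOH, H2O2, H2O, 0 °C to rt
Reagents that add atoms: hydrogen peroxide, OO
Why: Anti-Markovnikov hydroboration–oxidation; 9-BBN should react with the monosubstituted vinyl group far faster than with the trisubstituted alkene, and no bond to the carbinol stereocentre is touched.

Step 2
Reactants: 3 (3R)-3,7-dimethyloct-6-ene-1,3-diol
Product: 4 (4R)-2,2,4-trimethyl-4-(4-methylpent-3-en-1-yl)-1,3-dioxane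
Conditions: 2,2-dimethoxypropane, pyridinium p-toluenesulfonate (cat.), CH2Cl2, rt
Reagents that add atoms: 2,2-dimethoxypropane, COC(C)(C)OC
Why: Acid-catalysed transacetalisation should close the acetonide over the primary and tertiary hydroxyls, protecting both for the basic, nitroalkene and organometallic steps.

Step 3
Reactants: 4 (4R)-2,2,4-trimethyl-4-(4-methylpent-3-en-1-yl)-1,3-dioxane
Product: 6 3-[(4R)-2,2,4-trimethyl-1,3-dioxan-4-yl]propanal, via ozonide 5 (not isolated)
Conditions: O3, CH2Cl2, −78 °C; then Me2S, −78 °C to rt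
Reagents that add atoms: ozone, [O-][O+]=O
Why: Ozonolysis with reductive work-up should cleave the only alkene to the aldehyde; the ketone-derived acetal has no oxidisable acetal C–H.

Step 4
Reactants: 6 3-[(4R)-2,2,4-trimethyl-1,3-dioxan-4-yl]propanal
Product: 9 (4R)-2,2,4-trimethyl-4-[(3E)-4-nitrobut-3-en-1-yl]-1,3-dioxane, via nitro alcohol 7 (not isolated), via nitro mesylate 8 (not isolated)
Conditions: CH3NO2, 1,1,3,3-tetramethylguanidine (cat.), THF, 0 °C; then MsCl, Et3N, CH2Cl2, −20 to 0 °C
Reagents that add atoms: nitromethane, C[N+](=O)[O-]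
Why: Henry (nitroaldol) addition followed by mesylation and E1cB elimination should give the thermodynamically preferred E-nitroalkene.

Step 5
Reactants: 9 (4R)-2,2,4-trimethyl-4-[(3E)-4-nitrobut-3-en-1-yl]-1,3-dioxane
Product: 10 (2E)-2-nitro-5-[(4R)-2,2,4-trimethyl-1,3-dioxan-4-yl]pent-2-en-1-ol
Conditions: 37% aq. HCHO, imidazole (1 equiv), 2-aminobenzoic acid (10 mol %), THF, rt
Reagents that add atoms: formaldehyde, C=O
Why: Morita–Baylis–Hillman-type hydroxymethylation of a nitroalkene (imidazole adds to the β-carbon, the nitronate adds to formaldehyde, imidazole is expelled), expected to give the E isomer with the alkyl chain trans to nitro.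

Step 6
Reactants: 10 (2E)-2-nitro-5-[(4R)-2,2,4-trimethyl-1,3-dioxan-4-yl]pent-2-en-1-ol
Product: 11 (2E)-2-nitro-5-[(4R)-2,2,4-trimethyl-1,3-dioxan-4-yl]pent-2-en-1-yl acetate
Conditions: Ac2O, pyridine, CH2Cl2, 0 °C
Reagents that add atoms: acetic anhydride, CC(=O)OC(C)=O
Why: O-Acetylation turns the allylic oxygen into a leaving group, making the nitroalkene a 1,3-bis-electrophile.

Step 7
Reactants: 12 3-methylbutan-2-one; 13 (S)-1-phenylethan-1-amine
Product: 14 (S)-N-(3-methylbutan-2-ylidene)-1-phenylethan-1-amine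
Conditions: p-toluenesulfonic acid monohydrate (cat.), toluene, reflux, Dean–Stark trap; distillation
Reagents that add atoms: none
Why: Imine condensation driven by azeotropic removal of water; the amine stereocentre is not involved.

Step 8
Reactants: 11 (2E)-2-nitro-5-[(4R)-2,2,4-trimethyl-1,3-dioxan-4-yl]pent-2-en-1-yl acetate; 14 (S)-N-(3-methylbutan-2-ylidene)-1-phenylethan-1-amine
Product: 17 (3R,4R)-2,2-dimethyl-4-nitro-3-{2-[(4R)-2,2,4-trimethyl-1,3-dioxan-4-yl]ethyl}cyclohexan-1-one, via open-chain nitroallyl imine 15 (not isolated), via cyclic nitro imine 16 (not isolated)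
Conditions: THF, 0 °C to rt; then AcOH/NaOAc buffer (pH 4.5), THF/H2O, rt
Reagents that add atoms: water, O
Why: Proposed new method: the imine should react through its more substituted secondary-enamine tautomer, whose isopropylidene carbon adds in an aza-ene-type Michael step to the substituted alkene carbon of 11 (C2–C3); loss of acetate (overall SN2') leaves a CH2=C(NO2) unit, and the imine, now enolisable only toward its methyl group, closes the ring as the methyl-side enamine by 6-endo-trig Michael addition (C5–C6), after which mild hydrolysis frees the ketone and the auxiliary. The closest known reactions are the asymmetric Michael addition of 1-phenylethylamine imines of α-branched ketones to nitroalkenes (bond at the more substituted α-carbon) and the [3+3] carbocyclisation of ketone enamines with 2-nitroallyl esters; joining them with a chiral secondary enamine is the new element. C3 is set in the first, intermolecular bond formation: the E-nitroalkene should approach the enamine face anti to the phenyl group with the nitro group over the N–H, which turns the side chain outward and gives 3R. The nitro-bearing C4 is epimerisable and should settle trans to the side chain; it is erased in step 10. The step needs first attack by the isopropyl rather than the methyl α-carbon and attack at the substituted alkene terminus rather than at CH2OAc; the secondary-enamine mechanism secures the former and the conjugated nitroalkene the latter, while N-alkylation is reversible and C-alkylation is not.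

Step 9
Reactants: 17 (3R,4R)-2,2-dimethyl-4-nitro-3-{2-[(4R)-2,2,4-trimethyl-1,3-dioxan-4-yl]ethyl}cyclohexan-1-one
Product: 18 (1R,3R,4R)-2,2-dimethyl-4-nitro-3-{2-[(4R)-2,2,4-trimethyl-1,3-dioxan-4-yl]ethyl}cyclohexan-1-ol
Conditions: NaBH4, MeOH, 0 °C
Reagents that add atoms: none
Why: Small-hydride reduction should give the C1 alcohol cis to the side chain (equatorial), a temporary configuration whose purpose is to lock the chair with both substituents equatorial for steps 10 and 11; C1 is reset in steps 12 and 13.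

Step 10
Reactants: 18 (1R,3R,4R)-2,2-dimethyl-4-nitro-3-{2-[(4R)-2,2,4-trimethyl-1,3-dioxan-4-yl]ethyl}cyclohexan-1-ol
Product: 20 (2R,4R)-4-hydroxy-3,3-dimethyl-2-{2-[(4R)-2,2,4-trimethyl-1,3-dioxan-4-yl]ethyl}cyclohexan-1-one, via sodium nitronate 19 (not isolated)
Conditions: NaOMe, MeOH, 0 °C; O3, −78 °C; N2 purge, pH 7 phosphate buffer
Reagents that add atoms: ozone, [O-][O+]=O
Why: Nef reaction by ozonolysis of the nitronate should unveil the C4 ketone; the low temperature and neutral quench protect the adjacent C3 stereocentre, which is also shielded by the quaternary C2.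

Step 11
Reactants: 20 (2R,4R)-4-hydroxy-3,3-dimethyl-2-{2-[(4R)-2,2,4-trimethyl-1,3-dioxan-4-yl]ethyl}cyclohexan-1-one
Product: 21 (1R,3R,4S)-2,2,4-trimethyl-3-{2-[(4R)-2,2,4-trimethyl-1,3-dioxan-4-yl]ethyl}cyclohexane-1,4-diol
Conditions: CeCl3 (anhydrous), MeLi, THF, −78 °C; aq. NH4Cl
Reagents that add atoms: methyllithium, [Li]C
Why: Organocerium 1,2-addition (weakly basic, so enolisation is suppressed); in the locked chair the axial face of the C4 carbonyl is blocked by the axial methyl on C2, so methyl should enter equatorially, giving the axial C4 hydroxyl cis to the side chain.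

Step 12
Reactants: 21 (1R,3R,4S)-2,2,4-trimethyl-3-{2-[(4R)-2,2,4-trimethyl-1,3-dioxan-4-yl]ethyl}cyclohexane-1,4-diol
Product: 22 (3R,4S)-4-hydroxy-2,2,4-trimethyl-3-{2-[(4R)-2,2,4-trimethyl-1,3-dioxan-4-yl]ethyl}cyclohexan-1-one
Conditions: n-Pr4N[RuO4] (5 mol %), N-methylmorpholine N-oxide, 4 Å molecular sieves, CH2Cl2, rt
Reagents that add atoms: none
Why: Perruthenate-catalysed (Ley–Griffith) oxidation should convert only the secondary C1 alcohol; the tertiary alcohol and the acetonide are inert.

Step 13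
Reactants: 22 (3R,4S)-4-hydroxy-2,2,4-trimethyl-3-{2-[(4R)-2,2,4-trimethyl-1,3-dioxan-4-yl]ethyl}cyclohexan-1-one
Product: 24 (1S,3R,4S)-3-[(3R)-3,5-dihydroxy-3-methylpentyl]-2,2,4-trimethylcyclohexane-1,4-diol, via acetonide triol 23 (not isolated)
Conditions: LiBH(s-Bu)3 (L-Selectride), THF, −78 °C; then 80% aq. AcOH, rt
Reagents that add atoms: none
Why: The ring is now locked (side chain and C4 methyl equatorial), so the bulky hydride should attack the C1 ketone next to the gem-dimethyl carbon equatorially and give the axial alcohol trans to the side chain; the mild acid then hydrolyses the strained acetonide.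

Step 14
Reactants: 24 (1S,3R,4S)-3-[(3R)-3,5-dihydroxy-3-methylpentyl]-2,2,4-trimethylcyclohexane-1,4-diol; 25 umbelliferone (7-hydroxy-2H-chromen-2-one)
Product: 26 7-{[(3R)-5-[(1R,3S,6S)-3,6-dihydroxy-2,2,6-trimethylcyclohexyl]-3-hydroxy-3-methylpentyl]oxy}-2H-chromen-2-one (CNP0210598.2)
Conditions: PPh3, diisopropyl azodicarboxylate, THF, 0 °C to rt
Reagents that add atoms: none
Why: Mitsunobu etherification; only the primary hydroxyl should be activated and displaced by the acidic phenol, the two tertiary and the hindered axial secondary hydroxyls staying untouched, and no stereocentre is involved.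

**Compound list**

1 | (R)-(−)-linalool, (3R)-3,7-dimethylocta-1,6-dien-3-ol | CC(C)=CCC[C@@](C)(O)C=C | starting material
2 | 9-[(3S)-3-hydroxy-3,7-dimethyloct-6-en-1-yl]-9-borabicyclo[3.3.1]nonane (same spatial arrangement as 1; formed in the flask) | CC(C)=CCC[C@@](C)(O)CCB1C2CCCC1CCC2 | intermediate
3 | (3R)-3,7-dimethyloct-6-ene-1,3-diol | CC(C)=CCC[C@@](C)(O)CCO | intermediate
4 | (4R)-2,2,4-trimethyl-4-(4-methylpent-3-en-1-yl)-1,3-dioxane | CC(C)=CCC[C@@]1(C)OC(C)(C)OCC1 | intermediate
5 | 3,3-dimethyl-5-{2-[(4R)-2,2,4-trimethyl-1,3-dioxan-4-yl]ethyl}-1,2,4-trioxolane (ozonide, formed in the flask) | CC1(C)OOC(CC[C@@]2(C)OC(C)(C)OCC2)O1 | intermediate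
6 | 3-[(4R)-2,2,4-trimethyl-1,3-dioxan-4-yl]propanal | O=CCC[C@@]1(C)OC(C)(C)OCC1 | intermediate
7 | 1-nitro-4-[(4R)-2,2,4-trimethyl-1,3-dioxan-4-yl]butan-2-ol (both carbinol epimers, formed in the flask) | OC(CC[C@@]1(C)OC(C)(C)OCC1)C[N+](=O)[O-] | intermediate
8 | 1-nitro-4-[(4R)-2,2,4-trimethyl-1,3-dioxan-4-yl]butan-2-yl methanesulfonate (formed in the flask) | CS(=O)(=O)OC(CC[C@@]1(C)OC(C)(C)OCC1)C[N+](=O)[O-] | intermediate
9 | (4R)-2,2,4-trimethyl-4-[(3E)-4-nitrobut-3-en-1-yl]-1,3-dioxane | [O-][N+](=O)/C=C/CC[C@@]1(C)OC(C)(C)OCC1 | intermediate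
10 | (2E)-2-nitro-5-[(4R)-2,2,4-trimethyl-1,3-dioxan-4-yl]pent-2-en-1-ol | OC/C(=C\CC[C@@]1(C)OC(C)(C)OCC1)[N+](=O)[O-] | intermediate
11 | (2E)-2-nitro-5-[(4R)-2,2,4-trimethyl-1,3-dioxan-4-yl]pent-2-en-1-yl acetate | CC(=O)OC/C(=C\CC[C@@]1(C)OC(C)(C)OCC1)[N+](=O)[O-] | intermediate
12 | 3-methylbutan-2-one | CC(=O)C(C)C | starting material
13 | (S)-1-phenylethan-1-amine | C[C@H](N)c1ccccc1 | starting material
14 | (S)-N-(3-methylbutan-2-ylidene)-1-phenylethan-1-amine | CC(C)C(C)=N[C@@H](C)c1ccccc1 | intermediate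
15 | (S)-N-[(4R)-3,3-dimethyl-5-nitro-4-{2-[(4R)-2,2,4-trimethyl-1,3-dioxan-4-yl]ethyl}hex-5-en-2-ylidene]-1-phenylethan-1-amine (formed in the flask) | C=C([N+](=O)[O-])[C@H](CC[C@@]1(C)OC(C)(C)OCC1)C(C)(C)C(C)=N[C@@H](C)c1ccccc1 | intermediate
16 | (S)-N-[(3R,4R)-2,2-dimethyl-4-nitro-3-{2-[(4R)-2,2,4-trimethyl-1,3-dioxan-4-yl]ethyl}cyclohexylidene]-1-phenylethan-1-amine (formed in the flask) | CC1(C)[C@@H](CC[C@@]2(C)OC(C)(C)OCC2)[C@H]([N+](=O)[O-])CCC1=N[C@@H](C)c1ccccc1 | intermediate
17 | (3R,4R)-2,2-dimethyl-4-nitro-3-{2-[(4R)-2,2,4-trimethyl-1,3-dioxan-4-yl]ethyl}cyclohexan-1-one (trans; any C4 epimer converges in step 10) | CC1(C)[C@@H](CC[C@@]2(C)OC(C)(C)OCC2)[C@H]([N+](=O)[O-])CCC1=O | intermediate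
18 | (1R,3R,4R)-2,2-dimethyl-4-nitro-3-{2-[(4R)-2,2,4-trimethyl-1,3-dioxan-4-yl]ethyl}cyclohexan-1-ol (C1 hydroxyl cis to the side chain) | CC1(C)[C@@H](CC[C@@]2(C)OC(C)(C)OCC2)[C@H]([N+](=O)[O-])CC[C@H]1O | intermediate
19 | sodium nitronate of 18 (C4 sp2, formed in the flask) | CC1(C)[C@@H](CC[C@@]2(C)OC(C)(C)OCC2)C(CC[C@H]1O)=[N+]([O-])[O-].[Na+] | intermediate
20 | (2R,4R)-4-hydroxy-3,3-dimethyl-2-{2-[(4R)-2,2,4-trimethyl-1,3-dioxan-4-yl]ethyl}cyclohexan-1-one (ring C4 ketone) | CC1(C)[C@@H](CC[C@@]2(C)OC(C)(C)OCC2)C(=O)CC[C@H]1O | intermediate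
21 | (1R,3R,4S)-2,2,4-trimethyl-3-{2-[(4R)-2,2,4-trimethyl-1,3-dioxan-4-yl]ethyl}cyclohexane-1,4-diol | CC1(C)[C@@H](CC[C@@]2(C)OC(C)(C)OCC2)[C@@](C)(O)CC[C@H]1O | intermediate
22 | (3R,4S)-4-hydroxy-2,2,4-trimethyl-3-{2-[(4R)-2,2,4-trimethyl-1,3-dioxan-4-yl]ethyl}cyclohexan-1-one | CC1(C)[C@@H](CC[C@@]2(C)OC(C)(C)OCC2)[C@@](C)(O)CCC1=O | intermediate
23 | (1S,3R,4S)-2,2,4-trimethyl-3-{2-[(4R)-2,2,4-trimethyl-1,3-dioxan-4-yl]ethyl}cyclohexane-1,4-diol (formed in the flask) | CC1(C)[C@@H](CC[C@@]2(C)OC(C)(C)OCC2)[C@@](C)(O)CC[C@@H]1O | intermediate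
24 | (1S,3R,4S)-3-[(3R)-3,5-dihydroxy-3-methylpentyl]-2,2,4-trimethylcyclohexane-1,4-diol | CC1(C)[C@@H](CC[C@@](C)(O)CCO)[C@@](C)(O)CC[C@@H]1O | intermediate
25 | umbelliferone, 7-hydroxy-2H-chromen-2-one | O=c1ccc2ccc(O)cc2o1 | starting material
26 | 7-{[(3R)-5-[(1R,3S,6S)-3,6-dihydroxy-2,2,6-trimethylcyclohexyl]-3-hydroxy-3-methylpentyl]oxy}-2H-chromen-2-one | CC1(C)[C@@H](CC[C@@](C)(O)CCOc2ccc3ccc(=O)oc3c2)[C@@](C)(O)CC[C@@H]1O | target

**Step count and risks**

Total step count: 14. Longest linear sequence: 13 steps (steps 1 to 6 and 8 to 14, from (R)-linalool); step 7 is a one-step side branch.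

Steps most likely to fail:

Step 8 (bears the label). The first C–C bond may form through the methyl-side enamine (wrong regiochemistry), reversible N-alkylation may stall the carbocyclisation, or the facial selectivity at C3 may be low. Fallback by known reactions, starting from nitroalkene 9 and returning at 17: an enamine-catalysed Michael addition of isobutyraldehyde to 9, using the enantiomer of 1-(2-aminocyclohexyl)-3-[3,5-bis(trifluoromethyl)phenyl]thiourea that gives the 3R adduct, should give (3R)-2,2-dimethyl-4-nitro-3-{2-[(4R)-2,2,4-trimethyl-1,3-dioxan-4-yl]ethyl}butanal F1. Excess CH2=CHMgBr (THF, −78 °C; the nitronate formed first is inert) should give the allylic alcohol (5R)-4,4-dimethyl-6-nitro-5-{2-[(4R)-2,2,4-trimethyl-1,3-dioxan-4-yl]ethyl}hex-1-en-3-ol F2. Dess–Martin oxidation should give the vinyl ketone (5R)-4,4-dimethyl-6-nitro-5-{2-[(4R)-2,2,4-trimethyl-1,3-dioxan-4-yl]ethyl}hex-1-en-3-one F3, whose nitronate (catalytic 1,8-diazabicyclo[5.4.0]undec-7-ene) should close the ring by intramolecular Michael addition to give 17.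

Step 5. Base-induced deconjugation or oligomerisation of the aliphatic nitroalkene may outrun the hydroxymethylation. Fallback starting from aldehyde 6 and returning at 11: a Henry reaction of 6 with 2-nitroethanol should give 2-nitro-5-[(4R)-2,2,4-trimethyl-1,3-dioxan-4-yl]pentane-1,3-diol F4. Acetylation (Ac2O, pyridine) should give 2-nitro-5-[(4R)-2,2,4-trimethyl-1,3-dioxan-4-yl]pentane-1,3-diyl diacetate F5. Elimination of acetic acid with NaOAc, followed by equilibration of the allylic acetates with catalytic 1,4-diazabicyclo[2.2.2]octane, should give the conjugated primary acetate 11.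

Step 10. Oxidation of the nitronate may be incomplete, or the α-carbon C3 may epimerise under the basic conditions. Fallback avoiding base, starting from 18 and returning at 20: reduction of the nitro group (NiCl2·6H2O, NaBH4, MeOH) should give (1R,3R)-4-amino-2,2-dimethyl-3-{2-[(4R)-2,2,4-trimethyl-1,3-dioxan-4-yl]ethyl}cyclohexan-1-ol F6. Oxidative deamination with 3,5-di-tert-butyl-1,2-benzoquinone (MeOH, rt) and hydrolysis of the resulting imine with aqueous oxalic acid should give ketone 20.

**Further compounds**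

F1 | step 8 | (3R)-2,2-dimethyl-4-nitro-3-{2-[(4R)-2,2,4-trimethyl-1,3-dioxan-4-yl]ethyl}butanal | O=CC(C)(C)[C@@H](CC[C@@]1(C)OC(C)(C)OCC1)C[N+](=O)[O-]
F2 | step 8 | (5R)-4,4-dimethyl-6-nitro-5-{2-[(4R)-2,2,4-trimethyl-1,3-dioxan-4-yl]ethyl}hex-1-en-3-ol (carbinol epimers) | C=CC(O)C(C)(C)[C@@H](CC[C@@]1(C)OC(C)(C)OCC1)C[N+](=O)[O-]
F3 | step 8 | (5R)-4,4-dimethyl-6-nitro-5-{2-[(4R)-2,2,4-trimethyl-1,3-dioxan-4-yl]ethyl}hex-1-en-3-one | C=CC(=O)C(C)(C)[C@@H](CC[C@@]1(C)OC(C)(C)OCC1)C[N+](=O)[O-]
F4 | step 5 | 2-nitro-5-[(4R)-2,2,4-trimethyl-1,3-dioxan-4-yl]pentane-1,3-diol (diastereomer mixture) | OCC([N+](=O)[O-])C(O)CC[C@@]1(C)OC(C)(C)OCC1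
F5 | step 5 | 2-nitro-5-[(4R)-2,2,4-trimethyl-1,3-dioxan-4-yl]pentane-1,3-diyl diacetate | CC(=O)OCC([N+](=O)[O-])C(OC(C)=O)CC[C@@]1(C)OC(C)(C)OCC1
F6 | step 10 | (1R,3R)-4-amino-2,2-dimethyl-3-{2-[(4R)-2,2,4-trimethyl-1,3-dioxan-4-yl]ethyl}cyclohexan-1-ol (C4 epimers) | CC1(C)[C@@H](CC[C@@]2(C)OC(C)(C)OCC2)C(N)CC[C@H]1O
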